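The dioxane ring of the 2,3-dihydro-1,4-benzodioxine (C2 bears the carboxyl, C3 the catechol ring) is cut at C2–C3 and at O4–C4a. Both bonds are made in one operation from a (2-fluoroaryloxy)acetyl imide and 3,4-bis(allyloxy)benzaldehyde: a MgCl2-catalysed anti-aldol addition joins C2 to C3 and sets both stereocentres under control of one purchased oxazolidinone, and the freed C3–O then displaces fluoride at C4a. The step exploits two features: C2–H is alpha to the carboxyl, and C4a of ring A lies para to C7, whose acrylate makes C4a–F open to SNAr. The precursor already carries the complete (R)-lactate cinnamate side chain; only auxiliary hydrolysis and deallylation follow.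

Key step: step 9

Remark on locants: benzodioxine numbering is used throughout (O1, C2 carboxyl carbon, C3 aryl carbon, O4, C4a, C7 acrylate carbon, C8a); ring A is the benzo ring. The target is the cis (2S,3S) isomer, which corresponds to the anti-aldol adduct.

Assumption: the facial sense of the MgCl2-catalysed aldol is taken from the chelated (Z)-enolate model (attack anti to the benzyl group, as in enolate alkylation), which calls for the (R)-4-benzyl auxiliary to give (S) at C2.

**Step 1**
Reactants: 1 4-bromo-2-methoxyphenol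
Product: 2 1-(allyloxy)-4-bromo-2-methoxybenzene
Conditions: allyl bromide, K2CO3, DMF, rt
Reagents that add atoms: allyl bromide, C=CCBr
Why: Williamson ether synthesis; the phenoxide displaces bromide from allyl bromide by SN2.

**Step 2**
Reactants: 2 1-(allyloxy)-4-bromo-2-methoxybenzene; 3 methyl (2R)-oxirane-2-carboxylate
Product: 5 methyl (R)-aryl-lactate, via arylmagnesium bromide 4 (not isolated)
Conditions: Mg, THF, 45 °C; then CuI (10 mol%), 3, THF, −40 to −20 °C; aq. NH4Cl
Reagents that add atoms: none
Why: CuI-catalysed Grignard opening of the epoxide at its unsubstituted CH2 carbon should outrun addition to the ester at low temperature; the stereocentre of purchased 3 is not touched, so (R) is carried over.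

**Step 3**
Reactants: 5 methyl (R)-aryl-lactate
Product: 6 allyl (R)-aryl-lactate
Conditions: Ti(OiPr)4 (20 mol%), allyl alcohol, 90 °C
Reagents that add atoms: allyl alcohol, C=CCO
Why: Ti(OiPr)4-catalysed transesterification, helped by chelation of the alpha-hydroxy ester; the neutral medium should leave the stereocentre intact.

**Step 4**
Reactants: 6 allyl (R)-aryl-lactate; 7 Meldrum's acid
Product: 8 malonic half ester of 6
Conditions: toluene, 100 °C
Reagents that add atoms: none
Why: thermal ring-opening acylation of the secondary alcohol by Meldrum's acid, with loss of acetone, should give the malonic half ester without base.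

**Step 5**
Reactants: 8 malonic half ester of 6; 9 4-fluoro-3-hydroxybenzaldehyde
Product: 10 (E)-4-fluoro-3-hydroxycinnamate of 6
Conditions: pyridine, β-alanine (cat.), 50 °C
Reagents that add atoms: none
Why: Knoevenagel–Doebner condensation; decarboxylative elimination should give the (E)-cinnamate, and the free phenol is tolerated.

**Step 6**
Reactants: 11 (4R)-4-benzyl-1,3-oxazolidin-2-one; 12 bromoacetyl bromide
Product: 14 (4R)-4-benzyl-3-(bromoacetyl)-1,3-oxazolidin-2-one, via N-lithio oxazolidinone 13 (not isolated)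
Conditions: n-BuLi, THF, −78 °C; then 12, −78 to 0 °C
Reagents that add atoms: none
Why: N-acylation of the lithiated oxazolidinone by the acyl bromide, which at −78 °C is faster than SN2 at the CH2Br group; the stereocentre is purchased.

**Step 7**
Reactants: 10 (E)-4-fluoro-3-hydroxycinnamate of 6; 14 (4R)-4-benzyl-3-(bromoacetyl)-1,3-oxazolidin-2-one
Product: 15 (2-fluoroaryloxy)acetyl imide
Conditions: K2CO3, acetone, rt
Reagents that add atoms: none
Why: Williamson ether synthesis; SN2 of the phenoxide at the alpha-bromo imide should be much faster than acyl attack or reaction at the esters.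

**Step 8**
Reactants: 16 3,4-dihydroxybenzaldehyde
Product: 17 3,4-bis(allyloxy)benzaldehyde
Conditions: allyl bromide, K2CO3, DMF, 60 °C
Reagents that add atoms: allyl bromide, C=CCBr
Why: double Williamson ether synthesis on the catechol.

**Step 9**
Reactants: 15 (2-fluoroaryloxy)acetyl imide; 17 3,4-bis(allyloxy)benzaldehyde
Product: 19 cis-benzodioxane imide, via anti-aldol silyl ether 18 (not isolated)
Conditions: MgCl2 (20 mol%), Et3N, Me3SiCl, EtOAc, 23 °C; then volatiles removed, CsF, DMF, 0 to 23 °C
Reagents that add atoms: none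
Why: Et3N should enolise only the chelating aryloxyacetyl imide on MgCl2 to the magnesium (Z)-enolate, which adds to aldehyde 17 through a boat transition state and is trapped by Me3SiCl as the anti silyl ether 18 (MgCl2-catalysed direct anti-aldol reaction of an N-acyl oxazolidinone, an Evans auxiliary aldol). Fluoride then frees the C3 alkoxide, which attacks the fluorine-bearing C4a of ring A and expels fluoride through a Meisenheimer intermediate stabilised by the para acrylate at C7 (desilylative SNAr etherification), so the whole is a formal [4+2] annulation of the aldehyde C=O bond. The dioxane ring closes by 6-exo-trig addition–elimination at the aromatic carbon. C2 (S) is set by the (R)-benzyl group, which shields one face of the chelated enolate, and C3 (S) by the anti topology of the boat transition state; the SNAr step touches neither centre, so the anti adduct gives the cis ring. The step needs chemoselective enolisation (only the imide is a chelating 1,3-dicarbonyl), a single SNAr site (one C–F, para to the acceptor) and ring closure faster than retro-aldol or C2 epimerisation; the low steady concentration of alkoxide in the fluoride chain, the intramolecular six-ring closure and the A(1,3)-strained imide are expected to secure this.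

**Step 10**
Reactants: 19 cis-benzodioxane imide
Product: 21 cis-benzodioxane-2-carboxylic acid, via peroxy acid 20 (not isolated)
Conditions: LiOH, H2O2, THF/H2O, 0 °C; then aq. Na2SO3; 1 M HCl to pH 3
Reagents that add atoms: hydrogen peroxide, OO
Why: lithium hydroperoxide hydrolysis of an N-acyl oxazolidinone; the weakly basic, highly nucleophilic hydroperoxide should attack the activated exocyclic imide carbonyl in preference to the esters and without C2 epimerisation, and sulfite reduces the peroxy acid.

**Step 11**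
Reactants: 21 cis-benzodioxane-2-carboxylic acid
Product: 22 target acid
Conditions: Pd(PPh3)4 (10 mol%), morpholine, THF, rt, degassed; then dilute HCl
Reagents that add atoms: none
Why: Tsuji–Trost deallylation; Pd(PPh3)4 ionises the allyl ester and the four aryl allyl ethers to π-allyl complexes that morpholine traps, under conditions that should spare the cinnamate and all three stereocentres.

**Compound list**

1 | 4-bromo-2-methoxyphenol | COc1cc(Br)ccc1O | starting material
2 | 1-(allyloxy)-4-bromo-2-methoxybenzene | COc1cc(Br)ccc1OCC=C | intermediate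
3 | methyl (2R)-oxirane-2-carboxylate (methyl (R)-glycidate) | COC(=O)[C@H]1CO1 | starting material
4 | arylmagnesium bromide: [4-(allyloxy)-3-methoxyphenyl]magnesium bromide | COc1cc([Mg]Br)ccc1OCC=C | intermediate
5 | methyl (R)-aryl-lactate: methyl (2R)-3-[4-(allyloxy)-3-methoxyphenyl]-2-hydroxypropanoate | COC(=O)[C@H](O)Cc1ccc(OCC=C)c(OC)c1 | intermediate
6 | allyl (R)-aryl-lactate: allyl (2R)-3-[4-(allyloxy)-3-methoxyphenyl]-2-hydroxypropanoate | C=CCOC(=O)[C@H](O)Cc1ccc(OCC=C)c(OC)c1 | intermediate
7 | Meldrum's acid (2,2-dimethyl-1,3-dioxane-4,6-dione) | CC1(C)OC(=O)CC(=O)O1 | starting material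
8 | malonic half ester of 6: 3-{[(2R)-1-(allyloxy)-3-[4-(allyloxy)-3-methoxyphenyl]-1-oxopropan-2-yl]oxy}-3-oxopropanoic acid | C=CCOC(=O)[C@@H](Cc1ccc(OCC=C)c(OC)c1)OC(=O)CC(=O)O | intermediate
9 | 4-fluoro-3-hydroxybenzaldehyde | O=Cc1ccc(F)c(O)c1 | starting material
10 | (E)-4-fluoro-3-hydroxycinnamate of 6: allyl (2R)-3-[4-(allyloxy)-3-methoxyphenyl]-2-{[(2E)-3-(4-fluoro-3-hydroxyphenyl)prop-2-enoyl]oxy}propanoate | C=CCOC(=O)[C@@H](Cc1ccc(OCC=C)c(OC)c1)OC(=O)/C=C/c1ccc(F)c(O)c1 | intermediate
11 | (4R)-4-benzyl-1,3-oxazolidin-2-one | O=C1OC[C@@H](Cc2ccccc2)N1 | starting material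
12 | bromoacetyl bromide | BrCC(Br)=O | starting material
13 | N-lithio oxazolidinone: lithium salt of 11 | [Li]N1C(=O)OC[C@H]1Cc1ccccc1 | intermediate
14 | (4R)-4-benzyl-3-(bromoacetyl)-1,3-oxazolidin-2-one | BrCC(=O)N1C(=O)OC[C@H]1Cc1ccccc1 | intermediate
15 | (2-fluoroaryloxy)acetyl imide: allyl (2R)-3-[4-(allyloxy)-3-methoxyphenyl]-2-{[(2E)-3-(3-{2-[(4R)-4-benzyl-2-oxo-1,3-oxazolidin-3-yl]-2-oxoethoxy}-4-fluorophenyl)prop-2-enoyl]oxy}propanoate | C=CCOC(=O)[C@@H](Cc1ccc(OCC=C)c(OC)c1)OC(=O)/C=C/c1ccc(F)c(OCC(=O)N2C(=O)OC[C@H]2Cc2ccccc2)c1 | intermediate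
16 | 3,4-dihydroxybenzaldehyde | O=Cc1ccc(O)c(O)c1 | starting material
17 | 3,4-bis(allyloxy)benzaldehyde | O=Cc1ccc(OCC=C)c(OCC=C)c1 | intermediate
18 | anti-aldol silyl ether: allyl (2R)-3-[4-(allyloxy)-3-methoxyphenyl]-2-{[(2E)-3-(3-{[(2S,3S)-1-[(4R)-4-benzyl-2-oxo-1,3-oxazolidin-3-yl]-3-[3,4-bis(allyloxy)phenyl]-1-oxo-3-(trimethylsilyloxy)propan-2-yl]oxy}-4-fluorophenyl)prop-2-enoyl]oxy}propanoate | C=CCOC(=O)[C@@H](Cc1ccc(OCC=C)c(OC)c1)OC(=O)/C=C/c1ccc(F)c(O[C@H](C(=O)N2C(=O)OC[C@H]2Cc2ccccc2)[C@H](c2ccc(OCC=C)c(OCC=C)c2)O[Si](C)(C)C)c1 | intermediate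
19 | cis-benzodioxane imide: (4R)-4-benzyl-3-{[(2S,3S)-3-[3,4-bis(allyloxy)phenyl]-7-[(1E)-3-{[(2R)-1-(allyloxy)-3-[4-(allyloxy)-3-methoxyphenyl]-1-oxopropan-2-yl]oxy}-3-oxoprop-1-en-1-yl]-2,3-dihydro-1,4-benzodioxin-2-yl]carbonyl}-1,3-oxazolidin-2-one | C=CCOC(=O)[C@@H](Cc1ccc(OCC=C)c(OC)c1)OC(=O)/C=C/c1ccc2c(c1)O[C@H](C(=O)N1C(=O)OC[C@H]1Cc1ccccc1)[C@H](c1ccc(OCC=C)c(OCC=C)c1)O2 | intermediate
20 | peroxy acid: (2S,3S)-3-[3,4-bis(allyloxy)phenyl]-7-[(1E)-3-{[(2R)-1-(allyloxy)-3-[4-(allyloxy)-3-methoxyphenyl]-1-oxopropan-2-yl]oxy}-3-oxoprop-1-en-1-yl]-2,3-dihydro-1,4-benzodioxine-2-carboperoxoic acid | C=CCOC(=O)[C@@H](Cc1ccc(OCC=C)c(OC)c1)OC(=O)/C=C/c1ccc2c(c1)O[C@H](C(=O)OO)[C@H](c1ccc(OCC=C)c(OCC=C)c1)O2 | intermediate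
21 | cis-benzodioxane-2-carboxylic acid: (2S,3S)-3-[3,4-bis(allyloxy)phenyl]-7-[(1E)-3-{[(2R)-1-(allyloxy)-3-[4-(allyloxy)-3-methoxyphenyl]-1-oxopropan-2-yl]oxy}-3-oxoprop-1-en-1-yl]-2,3-dihydro-1,4-benzodioxine-2-carboxylic acid | C=CCOC(=O)[C@@H](Cc1ccc(OCC=C)c(OC)c1)OC(=O)/C=C/c1ccc2c(c1)O[C@H](C(=O)O)[C@H](c1ccc(OCC=C)c(OCC=C)c1)O2 | intermediate
22 | target acid: (2S,3S)-7-[(1E)-3-{[(1R)-1-carboxy-2-(4-hydroxy-3-methoxyphenyl)ethyl]oxy}-3-oxoprop-1-en-1-yl]-3-(3,4-dihydroxyphenyl)-2,3-dihydro-1,4-benzodioxine-2-carboxylic acid | COc1cc(C[C@@H](OC(=O)/C=C/c2ccc3c(c2)O[C@H](C(=O)O)[C@H](c2ccc(O)c(O)c2)O3)C(=O)O)ccc1O | target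

**Step count and risks**

Total step count: 11. Longest linear sequence: 9 steps (steps 1, 2, 3, 4, 5, 7, 9, 10, 11); steps 6 and 8 make the two side fragments.

Steps most likely to fail:

Step 9. The coordinating alpha-aryloxy group may erode the anti and facial selectivity of the magnesium enolate addition. After desilylation, retro-aldol, epimerisation at C2 or attack of the alkoxide on the oxazolidinone carbonyl may compete with the ring closure, which would lead to the trans ring or to loss of the auxiliary. The fallback sets out from 15 and comes back to the route at 19; it separates the two bond formations and changes the aldol manifold. The di-n-butylboron enolate of 15 ((n-Bu)2BOTf, iPr2NEt, CH2Cl2, −78 to 0 °C) would be added at −78 °C to aldehyde 17 precomplexed with Et2AlCl. This open-transition-state anti-aldol addition on the same chelated enolate face should give, after chromatography of the diastereomers, the free anti β-hydroxy imide F1. F1 would then be closed in a discrete SNAr step with KN(SiMe3)2 and 18-crown-6 in THF at −78 to −30 °C to give 19.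

Step 10. Perhydrolysis may not discriminate fully between the imide and the activated lactate allyl ester or the cinnamate linkage, and the basic medium may cause C2 epimerisation or ring-opening β-elimination. The fallback sets out from 19 and comes back at 22; it replaces hydrolysis by a non-basic, chelation-directed alcoholysis. Yb(OTf)3 (10 mol%) in allyl alcohol should activate only the chelating imide and give the benzodioxane allyl ester F2. The Pd(PPh3)4/morpholine deallylation then removes six allyl groups instead of five and gives 22 directly.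

Step 11. Cleavage of the aryl allyl ethers may stay incomplete, the electron-rich catechol may be C-allylated by the π-allyl complex, and the free catechol may be oxidised in the basic amine medium. The fallback sets out from 21 and comes back at 22; it changes the catalyst manifold to an amine-free, weakly acidic one. [CpRu(MeCN)3]PF6 (5 mol%), a cationic divalent ruthenium complex, with quinaldic acid in degassed MeOH at 30 °C should transfer all allyl groups to the solvent. No new compound is made on the way.

**Further compounds**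

F1 | step 9 | anti β-hydroxy imide: allyl (2R)-3-[4-(allyloxy)-3-methoxyphenyl]-2-{[(2E)-3-(3-{[(2S,3S)-1-[(4R)-4-benzyl-2-oxo-1,3-oxazolidin-3-yl]-3-[3,4-bis(allyloxy)phenyl]-3-hydroxy-1-oxopropan-2-yl]oxy}-4-fluorophenyl)prop-2-enoyl]oxy}propanoate | C=CCOC(=O)[C@@H](Cc1ccc(OCC=C)c(OC)c1)OC(=O)/C=C/c1ccc(F)c(O[C@H](C(=O)N2C(=O)OC[C@H]2Cc2ccccc2)[C@@H](O)c2ccc(OCC=C)c(OCC=C)c2)c1
F2 | step 10 | benzodioxane allyl ester: allyl (2S,3S)-3-[3,4-bis(allyloxy)phenyl]-7-[(1E)-3-{[(2R)-1-(allyloxy)-3-[4-(allyloxy)-3-methoxyphenyl]-1-oxopropan-2-yl]oxy}-3-oxoprop-1-en-1-yl]-2,3-dihydro-1,4-benzodioxine-2-carboxylate | C=CCOC(=O)[C@@H](Cc1ccc(OCC=C)c(OC)c1)OC(=O)/C=C/c1ccc2c(c1)O[C@H](C(=O)OCC=C)[C@H](c1ccc(OCC=C)c(OCC=C)c1)O2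
F0 | step 11 | none | none
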